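**Retrosynthetic overview**
1. Target 10 ⇒ phenol 9: the C4–OMe bond is made last by a chiral aryl iodide-catalysed para-methoxylative dearomatisation, which sets the quaternary centre.
2. Phenol 9 ⇒ racemic tertiary carbinol 7: an enantioconvergent organocatalytic transfer hydrogenation through para-quinone methide 8 sets the side-chain centre (first stereocentre).
3. Carbinol 7 ⇒ aryl methyl ketone 4 + benzylic Grignard reagent 6 (C7–C8 bond).
4. Ketone 4 ⇒ commercial phenol 1 by O-allylation and aromatic Claisen rearrangement.
5. Rings: both six-membered rings come from the aromatic starting materials; none is built, and the dienone ring arises from the phenol ring in the last step.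

The sense of induction of the two chiral catalysts is not assigned in advance; the enantiomer of each is chosen so that the stated product is formed.

**Step 1**
Reactants: 1 1-(4-hydroxy-2-methoxyphenyl)ethan-1-one
Product: 2 1-[2-methoxy-4-(prop-2-en-1-yloxy)phenyl]ethan-1-one
Conditions: allyl bromide (1.2 equiv), K2CO3 (1.5 equiv), acetone, reflux
Reagents that add atoms: allyl bromide, C=CCBr
Why: Williamson ether synthesis; the phenoxide is the only nucleophile present and allyl bromide is a reactive SN2 electrophile, no stereocentre is formed.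

**Step 2**
Reactants: 2 1-[2-methoxy-4-(prop-2-en-1-yloxy)phenyl]ethan-1-one
Product: 4 1-[4-hydroxy-2-methoxy-5-(prop-2-en-1-yl)phenyl]ethan-1-one, via cyclohexa-2,4-dienone tautomer 3 (not isolated)
Conditions: PhNEt2, 200 °C
Reagents that add atoms: none
Why: Aromatic Claisen rearrangement ([3,3]-sigmatropic shift, then tautomerisation of 3); migration should favour C5 (para to OMe) over C3, which lies between two oxygen substituents and is shielded by the methoxy group turned away from the acetyl group.

**Step 3**
Reactants: 4 1-[4-hydroxy-2-methoxy-5-(prop-2-en-1-yl)phenyl]ethan-1-one; 5 4-(chloromethyl)-1,2-dimethoxybenzene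
Product: 7 racemic 4-[1-(3,4-dimethoxyphenyl)-2-hydroxypropan-2-yl]-5-methoxy-2-(prop-2-en-1-yl)phenol, via (3,4-dimethoxybenzyl)magnesium chloride 6 (not isolated)
Conditions: 5 (2.5 equiv), Mg, THF, 0 °C; then 4, LaCl3·2LiCl (1 equiv), THF, 0 °C to rt; aq. NH4Cl
Reagents that add atoms: none
Why: Grignard formation and 1,2-addition to the ketone; one equivalent of 6 is used up by the phenol O–H, LaCl3·2LiCl activates the phenoxide-deactivated carbonyl and suppresses enolisation, and the carbinol centre may stay racemic because it is erased in step 4 (crude 7, or any styrene formed from it by loss of water, is used directly).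

**Step 4**
Reactants: 7 racemic 4-[1-(3,4-dimethoxyphenyl)-2-hydroxypropan-2-yl]-5-methoxy-2-(prop-2-en-1-yl)phenol
Product: 9 4-[(2S)-1-(3,4-dimethoxyphenyl)propan-2-yl]-5-methoxy-2-(prop-2-en-1-yl)phenol, via para-quinone methide 8 (not isolated)
Conditions: TRIP [3,3'-bis(2,4,6-triisopropylphenyl)-1,1'-binaphthyl-2,2'-diyl hydrogen phosphate] (5 mol %, enantiomer giving 2S), Hantzsch ester (diethyl 2,6-dimethyl-1,4-dihydropyridine-3,5-dicarboxylate, 1.5 equiv), 5 Å MS, toluene, 0 °C to rt
Reagents that add atoms: none
Why: Proposed new method: the chiral phosphoric acid ionises both enantiomers of 7 (loss of water) to the same achiral para-quinone methide 8, whose 5-methoxy group enforces one exocyclic geometry (E, methyl next to OMe) by A(1,3) strain; the phosphate then bridges the quinone methide carbonyl and the N–H of the Hantzsch ester, the allyl/H-differentiated ring edges orient the substrate in the catalyst pocket, and hydride is delivered to the Re face of the exocyclic carbon to give the 2S centre. The closest known reaction type is the chiral phosphoric acid/Hantzsch ester transfer hydrogenation of in situ generated ortho- and para-quinone methides that carry one aryl and one methyl group (1,1-diarylethane synthesis); new here is a quinone methide with two alkyl groups (methyl against arylmethyl) at the reacting carbon.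

**Step 5**
Reactants: 9 4-[(2S)-1-(3,4-dimethoxyphenyl)propan-2-yl]-5-methoxy-2-(prop-2-en-1-yl)phenol
Product: 10 (4S)-4-[(2S)-1-(3,4-dimethoxyphenyl)propan-2-yl]-4,5-dimethoxy-2-(prop-2-en-1-yl)cyclohexa-2,5-dien-1-one
Conditions: C2-symmetric 2,2'-[(2-iodo-1,3-phenylene)bis(oxy)]bis[N-(2,4,6-trimethylphenyl)propanamide] (10 mol %, catalyst enantiomer chosen for the 4S product), mCPBA (1.3 equiv), MeOH (20 equiv), CH2Cl2, −20 °C; then aq. NaHCO3/Na2S2O3
Reagents that add atoms: methanol, CO
Why: Proposed new method: mCPBA oxidises the C2-symmetric aryl iodide to a trivalent iodine species that binds the phenol oxygen of 9 inside a helical pocket held by the two intramolecular amide N–H···O hydrogen bonds; methanol, hydrogen-bonded to a catalyst amide carbonyl, then attacks the para carbon C4 in an associative SN2'-type step with loss of the aryl iodide, on the Si face, which gives 4S. This is also the face the substrate prefers, because in the rotamer with the side-chain C–H in the ring plane next to the 5-methoxy group it carries the small methyl and lies anti to the veratrylmethyl group, so catalyst and substrate control should be matched; the side-chain centre is untouched, and any C4 epimer is a diastereomer removable by chromatography. The closest known reaction types are the achiral PhI(OAc)2/MeOH para-methoxylative dearomatisation of 4-alkyl-3-alkoxyphenols to 4-alkyl-4-methoxycyclohexa-2,5-dienones and the chiral aryl iodide/mCPBA-catalysed enantioselective hydroxylative para-dearomatisation and spirolactonisation of phenols; new here is catalyst-controlled intermolecular delivery of methanol to the para carbon of a phenol that already bears a stereocentre.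

**Compound list**
1 | 1-(4-hydroxy-2-methoxyphenyl)ethan-1-one | CC(=O)c1ccc(O)cc1OC | starting material
2 | 1-[2-methoxy-4-(prop-2-en-1-yloxy)phenyl]ethan-1-one | CC(=O)c1ccc(OCC=C)cc1OC | intermediate
3 | 4-acetyl-3-methoxy-6-(prop-2-en-1-yl)cyclohexa-2,4-dien-1-one (racemic, not isolated) | CC(=O)C1=CC(CC=C)C(=O)C=C1OC | intermediate
4 | 1-[4-hydroxy-2-methoxy-5-(prop-2-en-1-yl)phenyl]ethan-1-one | CC(=O)c1cc(CC=C)c(O)cc1OC | intermediate
5 | 4-(chloromethyl)-1,2-dimethoxybenzene | COc1ccc(CCl)cc1OC | starting material
6 | (3,4-dimethoxybenzyl)magnesium chloride (not isolated) | COc1ccc(C[Mg]Cl)cc1OC | intermediate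
7 | 4-[1-(3,4-dimethoxyphenyl)-2-hydroxypropan-2-yl]-5-methoxy-2-(prop-2-en-1-yl)phenol (racemic) | C=CCc1cc(C(C)(O)Cc2ccc(OC)c(OC)c2)c(OC)cc1O | intermediate
8 | (4E)-4-[1-(3,4-dimethoxyphenyl)propan-2-ylidene]-5-methoxy-2-(prop-2-en-1-yl)cyclohexa-2,5-dien-1-one (not isolated) | C/C(Cc1ccc(OC)c(OC)c1)=C2/C=C(CC=C)C(=O)C=C2OC | intermediate
9 | 4-[(2S)-1-(3,4-dimethoxyphenyl)propan-2-yl]-5-methoxy-2-(prop-2-en-1-yl)phenol | C=CCc1cc([C@@H](C)Cc2ccc(OC)c(OC)c2)c(OC)cc1O | intermediate
10 | (4S)-4-[(2S)-1-(3,4-dimethoxyphenyl)propan-2-yl]-4,5-dimethoxy-2-(prop-2-en-1-yl)cyclohexa-2,5-dien-1-one | C=CCC1=C[C@@](OC)([C@@H](C)Cc2ccc(OC)c(OC)c2)C(OC)=CC1=O | target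

**Totals**
Total step count: 5. Longest linear sequence: 5 steps (from 1).

**Three steps most likely to fail**

Step 5 (proposed new step). Face control by the catalyst at the remote para carbon may be weak, mCPBA may touch the allyl group, or the benzylic C–H may be lost to give a quinone methide. The fallback uses known chemistry and sets out from 9: oxidation with PhI(OAc)2 in MeOH at 0 °C (substrate control only) gives 10 together with its C4 epimer (4R)-4-[(2S)-1-(3,4-dimethoxyphenyl)propan-2-yl]-4,5-dimethoxy-2-(prop-2-en-1-yl)cyclohexa-2,5-dien-1-one F7. The two diastereomers are separated by chromatography, and F7 is returned to 9 by reductive rearomatisation with Zn in AcOH and oxidised again. The fallback comes back to the route at 10.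

Step 4 (also a proposed new step, as a substrate extension). Discrimination between methyl and arylmethyl at the quinone methide may give low enantiomeric excess, or 8 may be lost to Friedel–Crafts dimerisation. The fallback uses known chemistry, sets out from 1 and Grignard reagent 6, and introduces the allyl group only after a metal-catalysed hydrogenation:
- Addition of 6 to 1 under the conditions of step 3 gives racemic 4-[1-(3,4-dimethoxyphenyl)-2-hydroxypropan-2-yl]-3-methoxyphenol F2.
- Dehydration with catalytic TsOH in toluene, followed by crystallisation, gives 4-[(1E)-1-(3,4-dimethoxyphenyl)prop-1-en-2-yl]-3-methoxyphenol F3.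
- Asymmetric hydrogenation of this trisubstituted stilbene-type alkene with [Ir(cod)(tBu-PHOX)][B(3,5-(CF3)2C6H3)4] (ligand enantiomer chosen for the S product; H2 50 bar, CH2Cl2) gives 4-[(2S)-1-(3,4-dimethoxyphenyl)propan-2-yl]-3-methoxyphenol F4.
- O-Allylation (allyl bromide, K2CO3, acetone) gives 1-[(2S)-1-(3,4-dimethoxyphenyl)propan-2-yl]-2-methoxy-4-(prop-2-en-1-yloxy)benzene F5.
- Claisen rearrangement (PhNEt2, 200 °C) proceeds through 4-[(2S)-1-(3,4-dimethoxyphenyl)propan-2-yl]-3-methoxy-6-(prop-2-en-1-yl)cyclohexa-2,4-dien-1-one F6 and comes back to the route at 9.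

Step 2. The Claisen rearrangement may give a mixture of C5 and C3 allyl isomers that is hard to separate. The fallback sets out from 1: bromination with NBS in MeCN at 0 °C (ortho to OH, para to OMe) gives 1-(5-bromo-4-hydroxy-2-methoxyphenyl)ethan-1-one F1. Stille coupling with allyltributylstannane and Pd(PPh3)4 in toluene at 100 °C then places the allyl group unambiguously and comes back to the route at 4, bypassing 2 and 3.

**Further compounds**
F1 | step 2 | 1-(5-bromo-4-hydroxy-2-methoxyphenyl)ethan-1-one | CC(=O)c1cc(Br)c(O)cc1OC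
F2 | step 4 | 4-[1-(3,4-dimethoxyphenyl)-2-hydroxypropan-2-yl]-3-methoxyphenol (racemic) | COc1cc(O)ccc1C(C)(O)Cc1ccc(OC)c(OC)c1
F3 | step 4 | 4-[(1E)-1-(3,4-dimethoxyphenyl)prop-1-en-2-yl]-3-methoxyphenol | C/C(=C\c1ccc(OC)c(OC)c1)c1ccc(O)cc1OC
F4 | step 4 | 4-[(2S)-1-(3,4-dimethoxyphenyl)propan-2-yl]-3-methoxyphenol | COc1cc(O)ccc1[C@@H](C)Cc1ccc(OC)c(OC)c1
F5 | step 4 | 1-[(2S)-1-(3,4-dimethoxyphenyl)propan-2-yl]-2-methoxy-4-(prop-2-en-1-yloxy)benzene | C=CCOc1ccc([C@@H](C)Cc2ccc(OC)c(OC)c2)c(OC)c1
F6 | step 4 | 4-[(2S)-1-(3,4-dimethoxyphenyl)propan-2-yl]-3-methoxy-6-(prop-2-en-1-yl)cyclohexa-2,4-dien-1-one (C6 epimers, not isolated) | C=CCC1C=C([C@@H](C)Cc2ccc(OC)c(OC)c2)C(OC)=CC1=O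
F7 | step 5 | (4R)-4-[(2S)-1-(3,4-dimethoxyphenyl)propan-2-yl]-4,5-dimethoxy-2-(prop-2-en-1-yl)cyclohexa-2,5-dien-1-one | C=CCC1=C[C@](OC)([C@@H](C)Cc2ccc(OC)c(OC)c2)C(OC)=CC1=O
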